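The data are calculated for substances that don't exist; scatter was added.

Q at 12 min is the number you ask for, and I get it in two steps: first I see whether the flasks have finished, then how much of the L charged has gone somewhere other than Q.

| flask | L | G | remark | time |
|---|---|---|---|---|
| violet | 0.20 M | 7 mM | run made earlier |  |
| grey | 0.20 M | 13 mM | run made earlier |  |
| amber | 0.20 M | 23 mM | run made earlier |  |
| green | 0.23 M | 10 mM | run made earlier |  |
| noon | 0.20 M | 10 mM |  | 12 min |
| dusk | 0.30 M | 15 mM |  | 12 min |
| winter | 0.060 M | 6.0 mM |  | 12 min |
| summer | 0.30 M | 30 mM |  | 12 min |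
| autumn | 0.80 M | 10 mM |  | 12 min |

- violet (time / min: Q / %, L / %): 0.500: 17, 77; 1.50: 37, 54; 3.00: 53, 31; 4.00: 60, 23; 6.00: 62, 8
- grey (time / min: Q / %, L / %): 1.33: 50, 39; 2.50: 66, 18; 4.00: 74, 7; 5.00: 75, 4; 6.00: 78, 4
- amber (time / min: Q / %, L / %): 0.500: 40, 55; 0.833: 57, 36; 1.50: 66, 17; 3.00: 77, 3; 6.00: 84, 0
- green (time / min: Q / %, L / %): 0.500: 22, 78; 1.50: 46, 44; 3.00: 62, 21; 4.00: 64, 12; 6.00: 70, 7

(scatter of a reading: 1.5 percentage points)

- the analysis behind the earlier runs scatters by 1.5 percentage points, standard deviation

* all flasks from highest to lowest amount of Q, in percent of the L charged, at 12 min (noon / dusk / winter / summer / autumn)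
* the amount of Q, in percent of the L charged of the flask you put first, at 12 min
* the amount of Q, in percent of the L charged of the flask you put last, at 12 min

L falls roughly exponentially in each run, and its lifetime shortens as G grows, so I treat it as pseudo-first-order, with a lifetime inversely proportional to G. In the violet run L goes from 77 % to 8 % between 0.500 min and 6.00 min, which is a lifetime of 2.43 min. Winter has less G than any other flask, so its lifetime comes to 2.83 min. Then 12 min is 4.24 lifetimes, which leaves about 1.44 % of its L, and I take the flasks as finished.

That leaves the missing share, the L charged that is neither L nor Q at the last reading: 30.0 % in violet and 16.0 % in amber. If the loss goes with how much L stands in the flask and for how long, the measure is L charged times lifetime, and that follows the charge ratio of L to G. This ratio is 28.6 in violet and 8.70 in amber. Between them the share climbs 0.7 percentage points per unit of ratio, and I call this the loss slope. The runs keep L between 0.20 M and 0.23 M, so the ratio is my bet and not a reading.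

Walking along the slope from amber, winter and summer, both at ratio 10.0, come to 83.1 % of Q. Noon and dusk, at 20.0, come to 76.0 %, and autumn, at 80.0, to 33.8 %.

The forecast you sent reads summer > dusk > noon > autumn > winter, with 86 % on top (range 82 % to 91 %) and 72 % at the bottom (range 62 % to 77 %), on the ground that “the final yield follows G”. There we part: it puts winter last, where my slope leaves winter level with summer at the top and puts autumn last.

The flasks give winter > summer > noon > dusk > autumn, with 85.7 % in winter and 37.0 % in autumn.

    J ⇌ G + Q (K = 0.230 M, k = 330 /min)
    L + Q → E (k = 0.760 /M/min)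
    L + G → J (k = 64.0 /M/min)

Held against the loss slope, winter stands at 85.7 % against my 83.1 %, and autumn at 37.0 % against my 33.8 %. Summer, with winter's ratio, gives 79.6 %, and dusk, with noon's ratio, gives 71.6 % against 74.1 %. The neighbour of autumn, charged with 0.32 M of L and otherwise as autumn, has a charge ratio of 32.0, so the slope gives it 67.7 % of Q. That flask holds 63.1 % of Q at 12.0 min, beside 35.2 % of E, each E counted as two L.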